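(The constants used here belong to no real substance; the flask was simulated.)

In this flask the exchange turns a spent carrier over at 15 /s with the salt as charged, while the target step uses a fresh carrier at 0.11 /s. The exchange is faster, so we hold it at equilibrium.

substrate 26 mM; salt in the second phase 28.6 mM; spent carrier 2.6 mM; volume of the second phase over the first 0.50

    2 substrate → self-condensation product (k1 = 0.030 /M/s)
    substrate + fresh carrier → target + spent carrier (k2 = 4.2 /M/s)
    spent carrier + salt in the second phase ⇌ fresh carrier + spent salt in the second phase (K3 = 0.17, k3 = 270 /M/s)
    fresh carrier → spent catalyst (k4 = 2.3 × 10⁻⁵ /s)

* apparent order in salt in the second phase when 20% of the substrate are converted (percent change of the rate of making target for one percent more salt in the second phase charged)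
* apparent order in spent carrier when 20% of the substrate are converted (percent change of the rate of making target for one percent more spent carrier charged)

- percentages count the substrate that a species holds: one self-condensation product counts as two
- where a step has two of a species, its rate is k times that concentration squared, and two are used at each turn
- in the second phase: salt in the second phase, spent salt in the second phase; everything else is in the first
- charges count per volume of the first phase; a concentration in a rate is the amount of a species over the volume of its own phase; every rate counts per litre of the first phase
- charge of substrate (flask): 26 mM

Fresh carrier dies at 2.3 × 10⁻⁵ /s, slower than the target step, so we drop that loss. Each target or fresh carrier then stands for one salt spent. The volume ratio cancels between the two salts, so c(fresh carrier)/c(spent carrier) is the exchange constant 0.17 times salt left over salt spent.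

The symmetric case is our zero: with that ratio at one, half the carrier is spent. The rate follows c(fresh carrier), and one percent on the ratio moves that by the spent share, one over one plus the ratio, the fraction of carrier standing spent.

We start from the symmetric case. At 10.0% conversion, with half the carrier fresh, we reckon the target step uses substrate at 3.89 to one against self-condensation, so the 5.20 mM of substrate used by 20% conversion gives 4.14 mM of target. Salt spent is then 5.44 mM, the ratio 0.724, and the spent share 0.580.

More carrier adds spent salt, as fresh carrier and as extra target, so we reckon the order in spent carrier at 0.793. One percent more salt charged lifts the salt left by 1.23 percent, so we reckon the order in salt as the spent share times that lift times the same trim, 0.568.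

The forecast says 0.58 and 0.8, with the carrier “held back by spent salt”. Our two orders stand slightly lower than these.

The flask gives 0.58 in salt and 0.80 in spent carrier. At 20% conversion, reached at 30.9 s, spent carrier held 57.4% of the catalyst. Later, with 38.8% of the salt left at 800 s, the same ratio gives a spent share of 90.3%, and the flask has spent carrier at 90.0%.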